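The terpenoid part is numbered as a drimane (ring A: C1–C5 and C10; ring B: C5–C10; C11 = OCH2; C12 = methyl on C8). The plan exploits ring B, a cyclohexene fused to ring A along C5–C10: an acyclic 1,7,9-decatriene, whose diene C7=C8–C9=C10 bears CH2SiMe3 on C8 and whose vinyl group C5=C6 is tied on through C1–C4, closes both rings in one intramolecular Diels–Alder step that forms C5–C10 and C6–C7. The resulting allylsilane then accepts the aryloxymethyl cation at C9, anti to the angular methyl, and the exocyclic alkene is finally moved into C7=C8.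

Key step: step 4

Remark: the SMILES places C11 trans to the C10 methyl (H-9 cis to it, i.e. the 9-epi-drimane series), and the route is built for that configuration; 4-pentynal is taken as a purchased compound.

Step 1
Reactants: 1 4-pentynal; 2 prenylmagnesium chloride
Product: 5 (4S)-3,3-dimethyloct-1-en-7-yn-4-ol, via prenylborane 3 (not isolated), via borinate ester 4 (not isolated)
Conditions: 2, (+)-Ipc2BOMe, Et2O–THF, −78 to 0 °C; then 1, −78 °C; then NaOH, H2O2, 0 °C to rt
Reagents that add atoms: none
Why: Brown asymmetric allylboration with a prenylborane (reverse prenylation) transfers the allyl group with allylic transposition through a six-membered chair transition state, building the C3–C4 bond and the C4 quaternary centre, and the isopinocampheyl groups derived from (−)-α-pinene should select the aldehyde face that gives the (S)-carbinol C3.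

Step 2
Reactants: 5 (4S)-3,3-dimethyloct-1-en-7-yn-4-ol; 6 (2-bromoallyl)trimethylsilane
Product: 8 (4S,7E)-3,3,7-trimethyl-9-[(trimethylsilyl)methyl]deca-1,7,9-trien-4-ol, via alkenylalane 7 (not isolated)
Conditions: AlMe3 (3 equiv), Cp2ZrCl2 (20 mol%), CH2Cl2, 0 °C to rt; then 6, Pd(PPh3)4 (5 mol%), ZnCl2 (cocatalyst), THF, rt
Reagents that add atoms: trimethylaluminium, C[Al](C)C
Why: Negishi zirconium-catalysed carboalumination adds methyl and aluminium syn across the terminal alkyne (methyl on C10, so the chain ends up trans to the new C9–C8 bond, E), and the alkenylalane is then joined to the alkenyl bromide with retention by palladium-catalysed Negishi cross-coupling, the hydroxyl being masked as its aluminium alkoxide.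

Step 3
Reactants: 8 the trienol
Product: 9 (4S,7E)-3,3,7-trimethyl-9-[(trimethylsilyl)methyl]deca-1,7,9-trien-4-yl acetate
Conditions: Ac2O, Et3N, DMAP (cat.), CH2Cl2, rt
Reagents that add atoms: acetic anhydride, CC(=O)OC(C)=O
Why: DMAP-catalysed acylation of the hindered secondary alcohol installs the C3 acetate of the target without touching a stereocentre.

Step 4
Reactants: 9 the triene acetate
Product: 10 (2S,4aR,8aR)-1,1,4a-trimethyl-6-[(trimethylsilyl)methyl]-1,2,3,4,4a,7,8,8a-octahydronaphthalen-2-yl acetate (trans-fused; 3β-OAc, 5α-H, 10β-CH3, C8=C9, CH2SiMe3 on C8)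
Conditions: PhMe (0.01 M), BHT (cat.), sealed tube, 200 °C
Reagents that add atoms: none
Why: Concerted, asynchronous thermal [4+2] cycloaddition (type 1 intramolecular Diels–Alder reaction) in which the diene C7=C8–C9=C10 adds suprafacially to the unactivated vinyl group C5=C6, forming C6–C7 and C5–C10 and leaving C8=C9 as part of an allylsilane. The closest known reaction type is the thermal cyclization of unactivated 1,7,9-decatrienes to octalins, combined with the use of 2-(silylmethyl)-1,3-dienes as Diels–Alder dienes ahead of a Hosomi–Sakurai step. Ring B is closed as the cycloaddition ring itself (both new bonds), and ring A through the C5–C10 bond by the four-atom tether C1–C4 in the fused, not bridged, mode. C10 and C5 are set trans to each other by the anti transition state with a chair-like tether, in which the C10 methyl and H-5 are axial and the diene and dienophile arms equatorial; C3 controls the face because its acetoxy group stays equatorial on that chair, which places the C10 methyl cis and H-5 trans to it. The step needs trans over cis ring fusion and one of the two diene faces: the E geometry of C9=C10 (tether outside, methyl inside) allows the anti arrangement, the C4 gem-dimethyl group speeds ring closure (Thorpe–Ingold effect) and C3 supplies the facial bias. Both selectivities are expected to be only moderate, so minor diastereomers are to be removed here; no Lewis acid is present, so the allylsilane survives for step 6.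

Step 5
Reactants: 11 isofraxidin (7-hydroxy-6,8-dimethoxycoumarin); 12 bromomethyl acetate
Product: 13 [(6,8-dimethoxy-2-oxo-2H-chromen-7-yl)oxy]methyl acetate
Conditions: Ag2O, 4 Å molecular sieves, MeCN, rt, dark
Reagents that add atoms: none
Why: Silver-oxide-mediated O-alkylation of the phenol (Williamson-type SN2 at the bromomethyl carbon) gives the acyloxymethyl aryl ether without strong base, which avoids acyl transfer and lactone opening.

Step 6
Reactants: 10 the octalin allylsilane; 13 the acetoxymethyl ether of isofraxidin
Product: 14 [(2S,4aS,5R,8aR)-5-{[(6,8-dimethoxy-2-oxo-2H-chromen-7-yl)oxy]methyl}-1,1,4a-trimethyl-6-methylidenedecahydronaphthalen-2-yl] acetate (C11 on the α face of C9, exocyclic C8=C12)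
Conditions: TMSOTf (0.3 equiv), 2,6-di-tert-butyl-4-methylpyridine, CH2Cl2, −78 to −30 °C; aq. NaHCO3
Reagents that add atoms: none
Why: Hosomi–Sakurai reaction in which the silyl triflate ionises the acetal acetate to the aryloxymethyl cation, which the allylsilane takes up at C9 (SE2′) by axial attack on the α face, anti to the pseudoaxial C10 methyl, so that C11 is set trans to that methyl and loss of silicon leaves the exocyclic C8=C12 alkene regiospecifically.

Step 7
Reactants: 14 the exocyclic alkene
Product: 15 the target, [(2S,4aS,5R,8aR)-5-{[(6,8-dimethoxy-2-oxo-2H-chromen-7-yl)oxy]methyl}-1,1,4a,6-tetramethyl-1,2,3,4,4a,5,8,8a-octahydronaphthalen-2-yl] acetate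
Conditions: Co(salen)Cl [salen = N,N′-bis(3,5-di-tert-butylsalicylidene)-1,2-cyclohexanediamine dianion; trivalent cobalt] (3 mol%), PhSiH3 (6 mol%), C6H6, rt
Reagents that add atoms: none
Why: Cobalt-hydride hydrogen-atom-transfer alkene isomerization, in which H-atom addition to the methylene carbon gives the tertiary C8 radical and hydrogen abstraction from the accessible C7 methylene, rather than from the shielded tertiary C9–H, should give the trisubstituted C7=C8 alkene (the known one-position selectivity of this reaction type) without touching C9.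

Compound list
1 | 4-pentynal | C#CCCC=O | starting material
2 | prenylmagnesium chloride (3-methylbut-2-enylmagnesium chloride) | CC(C)=CC[Mg]Cl | starting material
3 | (+)-B-(3-methylbut-2-enyl)diisopinocampheylborane (isopinocampheyl groups from (−)-α-pinene) | CC(C)=CCB([C@H]1C[C@H]2C[C@@H]([C@@H]1C)C2(C)C)[C@H]1C[C@H]2C[C@@H]([C@@H]1C)C2(C)C | intermediate
4 | (4S)-3,3-dimethyloct-1-en-7-yn-4-yl diisopinocampheylborinate | C#CCC[C@H](OB([C@H]1C[C@H]2C[C@@H]([C@@H]1C)C2(C)C)[C@H]1C[C@H]2C[C@@H]([C@@H]1C)C2(C)C)C(C)(C)C=C | intermediate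
5 | (4S)-3,3-dimethyloct-1-en-7-yn-4-ol | C=CC(C)(C)[C@@H](O)CCC#C | intermediate
6 | (2-bromoallyl)trimethylsilane | C=C(Br)C[Si](C)(C)C | starting material
7 | (E)-alkenyl(dimethyl)alane of 5, as its dimethylaluminium alkoxide | C=CC(C)(C)[C@@H](O[Al](C)C)CC/C(C)=C/[Al](C)C | intermediate
8 | (4S,7E)-3,3,7-trimethyl-9-[(trimethylsilyl)methyl]deca-1,7,9-trien-4-ol | C=CC(C)(C)[C@@H](O)CC/C(C)=C/C(=C)C[Si](C)(C)C | intermediate
9 | (4S,7E)-3,3,7-trimethyl-9-[(trimethylsilyl)methyl]deca-1,7,9-trien-4-yl acetate | C=CC(C)(C)[C@@H](OC(C)=O)CC/C(C)=C/C(=C)C[Si](C)(C)C | intermediate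
10 | (2S,4aR,8aR)-1,1,4a-trimethyl-6-[(trimethylsilyl)methyl]-1,2,3,4,4a,7,8,8a-octahydronaphthalen-2-yl acetate | C[Si](C)(C)CC1=C[C@@]2(C)CC[C@H](OC(C)=O)C(C)(C)[C@@H]2CC1 | intermediate
11 | isofraxidin (7-hydroxy-6,8-dimethoxycoumarin) | COc1cc2ccc(=O)oc2c(OC)c1O | starting material
12 | bromomethyl acetate | CC(=O)OCBr | starting material
13 | [(6,8-dimethoxy-2-oxo-2H-chromen-7-yl)oxy]methyl acetate | COc1cc2ccc(=O)oc2c(OC)c1OCOC(C)=O | intermediate
14 | [(2S,4aS,5R,8aR)-5-{[(6,8-dimethoxy-2-oxo-2H-chromen-7-yl)oxy]methyl}-1,1,4a-trimethyl-6-methylidenedecahydronaphthalen-2-yl] acetate | COc1cc2ccc(=O)oc2c(OC)c1OC[C@@H]1C(=C)CC[C@H]2C(C)(C)[C@@H](OC(C)=O)CC[C@]12C | intermediate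
15 | [(2S,4aS,5R,8aR)-5-{[(6,8-dimethoxy-2-oxo-2H-chromen-7-yl)oxy]methyl}-1,1,4a,6-tetramethyl-1,2,3,4,4a,5,8,8a-octahydronaphthalen-2-yl] acetate | COc1cc2ccc(=O)oc2c(OC)c1OC[C@@H]1C(C)=CC[C@H]2C(C)(C)[C@@H](OC(C)=O)CC[C@]12C | target

Total step count: 7. Longest linear sequence: 6 steps (steps 1, 2, 3, 4, 6 and 7; step 5 is a one-step side branch).

Steps most likely to fail

Step 4. The unactivated cycloaddition may be too slow at the temperature the substrate tolerates, so that reversible [1,5]-hydrogen shifts of the inside methyl of the diene and polymerization compete. In addition the cis/trans ring-fusion ratio and the facial control by the equatorial C3 acetoxy group may both be low. The fallback activates the dienophile with a group that is removed afterwards. It sets out from 9: cross-metathesis with phenyl vinyl sulfone in excess (second-generation Hoveyda–Grubbs catalyst, CH2Cl2, 40 °C) should give the (E)-vinyl sulfone, (4S,1E,7E)-3,3,7-trimethyl-1-(phenylsulfonyl)-9-[(trimethylsilyl)methyl]deca-1,7,9-trien-4-yl acetate F1. This should cyclize in toluene at about 110–140 °C through the anti transition state with the sulfonyl group endo, to the 6α-phenylsulfonyl octalin, (2S,4aR,8S,8aR)-1,1,4a-trimethyl-8-(phenylsulfonyl)-6-[(trimethylsilyl)methyl]-1,2,3,4,4a,7,8,8a-octahydronaphthalen-2-yl acetate F2. Reductive desulfonylation (Na(Hg), Na2HPO4, THF–MeOH, −20 °C) comes back to the route at 10.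

Step 6. The mixed acetal may ionise in the wrong sense (loss of the coumarinolate instead of acetate), the aryloxymethyl cation may alkylate a second coumarin ring, or the allylsilane may simply be protodesilylated. The fallback forms the C9–C11 bond first and the ether bond second. It sets out from 10: Sakurai reaction with formaldehyde (paraformaldehyde, Me2AlCl, CH2Cl2, −78 to 0 °C), with the same α-face attack, should give the homoallylic alcohol, [(2S,4aS,5R,8aR)-5-(hydroxymethyl)-1,1,4a-trimethyl-6-methylidenedecahydronaphthalen-2-yl] acetate F3. Mitsunobu etherification with isofraxidin 11 (PPh3, DIAD, toluene, 0 to 60 °C) comes back to the route at 14.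

Step 7. Hydrogen abstraction may occur at C9 instead of C7, which would give the tetrasubstituted C8=C9 alkene and erase the C9 stereocentre, or the hindered exocyclic alkene may not react. The fallback replaces isomerization by a regiodefined enol triflate. It sets out from 14: oxidative cleavage of the methylidene group (OsO4 cat., NaIO4, 2,6-lutidine, dioxane–water) should give the 12-nor-8-ketone, the 8-oxo analogue of 14 with the 9α-aryloxymethyl group retained, F4. Kinetic enolization towards C7 at −78 °C and O-triflation (KHMDS, N-(5-chloro-2-pyridyl)triflimide, THF) should give the C7=C8 enol triflate F5. Stille methylation (SnMe4, Pd(PPh3)4, LiCl, DMF, 60 °C) comes back to the route at 15. In this fallback the ketone must not be exposed to equilibrating base, since C9 then epimerizes or loses the aryloxide.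

Further compounds
F1 | step 4 | (4S,1E,7E)-3,3,7-trimethyl-1-(phenylsulfonyl)-9-[(trimethylsilyl)methyl]deca-1,7,9-trien-4-yl acetate | O=S(=O)(c1ccccc1)/C=C/C(C)(C)[C@@H](OC(C)=O)CC/C(C)=C/C(=C)C[Si](C)(C)C
F2 | step 4 | (2S,4aR,8S,8aR)-1,1,4a-trimethyl-8-(phenylsulfonyl)-6-[(trimethylsilyl)methyl]-1,2,3,4,4a,7,8,8a-octahydronaphthalen-2-yl acetate | C[Si](C)(C)CC1=C[C@@]2(C)CC[C@H](OC(C)=O)C(C)(C)[C@@H]2[C@@H](S(=O)(=O)c3ccccc3)C1
F3 | step 6 | [(2S,4aS,5R,8aR)-5-(hydroxymethyl)-1,1,4a-trimethyl-6-methylidenedecahydronaphthalen-2-yl] acetate | OC[C@@H]1C(=C)CC[C@H]2C(C)(C)[C@@H](OC(C)=O)CC[C@]12C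
F4 | step 7 | 12-nor-8-oxo analogue of 14 (9α-aryloxymethyl, 3β-acetoxy, trans-decalin) | COc1cc2ccc(=O)oc2c(OC)c1OC[C@@H]1C(=O)CC[C@H]2C(C)(C)[C@@H](OC(C)=O)CC[C@]12C
F5 | step 7 | C7=C8 enol trifluoromethanesulfonate of F4 | COc1cc2ccc(=O)oc2c(OC)c1OC[C@@H]1C(OS(=O)(=O)C(F)(F)F)=CC[C@H]2C(C)(C)[C@@H](OC(C)=O)CC[C@]12C
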